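## Analysis of the target

Target 21 is an isoflavone: a 4H-chromen-4-one (benzo ring A fused to pyranone ring C) that carries a 2,4-dihydroxyphenyl ring B on C3, hydroxyls on C5 and C7, and a 2-methylbut-3-en-2-yl (1,1-dimethylallyl) group on C8. It has no stereocentre and no configured double bond, so the problem is one of regiochemistry and functional-group handling. Four phenols of different character are present: 5-OH is hydrogen-bonded to the C4 carbonyl, 7-OH is a vinylogous acid, and 2'-OH and 4'-OH are ordinary resorcinol hydroxyls. C2 of the chromone is open to alkoxide or hydroxide, the vinyl group next to 7-OH can be captured by that hydroxyl under strong acid, and an ortho-(1,1-dimethylallyl)phenol can rearrange further on long heating. The hard points are the quaternary benzylic carbon at C8 rather than C6 (both positions lie between two oxygenated carbons), the differentiation of O7 from three other phenolic oxygens, and the joining of two electron-rich aryl units through C2–C3–C4 without strong acid. The strategy rests on ring A: C8a bears O1, its neighbour C4a bears the C4 carbonyl, and C5 with its oxygen sits beside C4a. An aryne drawn across C4a–C8a is therefore polarised by the C5 oxygen so that an oxygen nucleophile enters at C8a and the carbanion appears at C4a. Because C2 carries only hydrogen, the remaining atoms of ring C (O1, C2, C3, C4) are those of a formylated arylacetate in its enol form.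

## Retrosynthetic reasoning

21 from 20: the two acetal C–O bonds on ring B are cut last. The ring B oxygens must stay masked while O7 is alkylated, and the acetals are the only groups in 20 that mild acid removes. The forward step has to cleave them without protonating the vinyl group.

20 from 18: the C8–C(quaternary) bond is cut in a retro-[3,3] sense, which leads to the O7 prenyl ether 18. A pericyclic shift makes the quaternary carbon without any hindered carbon electrophile, and the allyl inversion turns a prenyl ether into exactly the 1,1-dimethylallyl group. The forward reaction has to choose C8 over C6.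

18 from 17 from 16: the O7–CH2 bond is cut, then the two benzyl ethers on ring A. Benzyl on ring A and methoxymethyl on ring B are orthogonal, so hydrogenolysis frees only the 5,7-diol 17, and of its two hydroxyls only the non-chelated, more acidic O7 should alkylate.

16 from 6 and 12 (through aryne 13): O1–C8a and C4–C4a are cut together. This divides the molecule into two halves of similar size, each three steps from a purchasable compound. Ring A comes from a symmetrical phenol, and all carbon atoms of ring C arrive with ring B. Cutting O1–C2 and C2–C3 instead (the deoxybenzoin route) would require a pre-acylated ring A. The forward reaction needs the aryne to take up oxygen at one carbon and the ester carbonyl at the other, in that orientation.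

6 from 3, 2 and 1: the O–Tf, C–Si and C–Br bonds are cut in turn. An ortho-bromophenol is the standard entry to an ortho-silylaryl triflate by O-silylation, halogen–metal exchange with O-to-C silyl shift, and triflation. In 1 both positions ortho to the hydroxyl are equivalent and each lies beside a benzyloxy group, which is the arrangement the aryne needs.

12 from 9 and 10, 9 from 8, 8 from 7: the bond between the future C3 and C2 is cut as a crossed Claisen condensation of arylacetate 9 with formate 10. The acetals are placed on 8 after esterification of acid 7.

## Alternatives that were turned down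

Alternative 1: The quaternary carbon is built first, on a monocyclic ring A precursor, by forming its C–CH3 and C–vinyl bonds.
- Forward key step: 2-acetyl-3,5-bis(methoxymethoxy)phenyl tert-butyl carbonate A2 is treated with methylmagnesium bromide A3, which adds to the ketone. The carbonate group shifts to the new tertiary alkoxide and departs, an ortho-quinone methide with an isopropylidene terminus appears, and vinylmagnesium bromide A4 adds to that terminus. The product is 3,5-bis(methoxymethoxy)-2-(2-methylbut-3-en-2-yl)phenol A1.
- For: the side chain is placed by construction next to the one free hydroxyl (the later O1), so no C6/C8 question arises, and one flask forms both bonds.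
- Against: the quinone methide has six allylic hydrogens on its terminus and can tautomerise by 1,5-hydrogen shift to an ortho-isopropenyl phenol in competition with conjugate addition at a hindered, disubstituted carbon. After A1, rings C and B are still missing. They would have to come from C-acylation of an acid-sensitive phenol (two acetals and a vinyl group) at one of two open positions, followed by formylative closure, so the difficult C–C bond formation comes late in a linear sequence.
- Comparison: this alternative is stronger on placement of the side chain. The chosen route offers convergence, a ring A partner three steps from a symmetrical phenol, and keeps the side chain out of the synthesis until two steps before the end.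

Alternative 2: Ring A itself is assembled by a Danheiser benzannulation that forms C8–C8a and C6–C7.
- Forward key step: 3-[(4-methoxyphenyl)methoxy]cyclobut-2-en-1-one A6 is heated with [(3,3-dimethylpent-4-en-1-yn-1-yl)oxy]tri(propan-2-yl)silane A7. The cyclobutenone opens to a vinylketene, which adds the electron-rich alkyne in a [2+2] sense. The new cyclobutenone opens again and the dienylketene closes by six-electron electrocyclisation and tautomerises to 5-[(4-methoxyphenyl)methoxy]-2-(2-methylbut-3-en-2-yl)-3-{[tri(propan-2-yl)silyl]oxy}phenol A5.
- For: the quaternary carbon is in place without ambiguity, and the three ring A oxygens emerge fully differentiated (free hydroxyl for O1, silyl ether for O7, benzylic ether for O5). On both counts it is stronger than the chosen route.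
- Against: A7 is a sensitive ynol ether that needs a multistep homologation of a hindered ester, and A6 must also be made. The annulation delivers only a benzene ring. The heterocycle and ring B would still have to be attached by acylation ortho to the free hydroxyl of A5, with the same acid-sensitivity and site problems as in Alternative 1.
- Comparison: it buys regiochemical certainty with the longest sequence of the four. The chosen route offers one step that joins both halves and closes ring C, and it accepts a Claisen rearrangement whose preference for C8 is expected but must be verified.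

Alternative 3: Ring C is cut at C3–C4 and O1–C2, the retron of a hetero-Diels–Alder reaction.
- Forward key step: 5-(methoxymethoxy)-2,2-dimethyl-7-[(3-methylbut-2-en-1-yl)oxy]-4H-1,3-benzodioxin-4-one A9 is irradiated near 300 nm. It extrudes the ketone of its acetal and gives an ortho-quinone ketene. The nucleophilic carbon of 4-{(E)-2-[2,4-bis(methoxymethoxy)phenyl]ethenyl}morpholine A10 adds to the ketene carbon, the phenolic oxygen closes onto the iminium carbon, and loss of the secondary amine gives 3-[2,4-bis(methoxymethoxy)phenyl]-5-(methoxymethoxy)-7-[(3-methylbut-2-en-1-yl)oxy]-4H-chromen-4-one A8.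
- For: it is as convergent as the chosen route, the ring fusion is fixed because acyl carbon and oxygen are already on ring A, and acylation of an enamine by a ketene is C-selective, so it is stronger than the chosen key step on the O- versus C-attack question. It also needs no hydrogenolysis or O-alkylation after the key step, because A8 already carries the O7 prenyl group.
- Against: the photolysis must run in the presence of other chromophores. The aryl enamine can isomerise or cycloadd, the allyl aryl ether can undergo a photochemical Claisen shift or cleavage, and the isoflavone product absorbs at the same wavelength. O5 is an acetal and not a hydrogen-bonded hydroxyl at the Claisen stage, and three acetals, one of them at the hindered C5 oxygen, must finally be removed by acid next to the vinyl group.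
- Comparison: it matches the chosen route in step economy and is arguably shorter. The chosen route offers a ground-state, fluoride-triggered annulation at moderate temperature, a free 5-hydroxyl during the Claisen step, and only two acetals to remove.

Key step: step 7

Assumption: formyl ester 12 is an equilibrating mixture of the hydrogen-bonded Z enol, the E enol and the aldehyde; it is numbered and drawn as the Z enol, since all forms give the same enolate 14.

## Route

Step 1
Reactants: 1 3,5-bis(benzyloxy)phenol
Product: 2 3,5-bis(benzyloxy)-2-bromophenol
Conditions: NBS (1.0 equiv), CH2Cl2, −78 °C to 0 °C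
Reagents that add atoms: N-bromosuccinimide, O=C1CCC(=O)N1Br
Why: Electrophilic aromatic bromination; the hydroxyl is the strongest activator and, in a non-polar solvent, hydrogen-bonds the reagent, so bromine should enter at C2 beside it and not at the more crowded C4 between the two benzyloxy groups. One equivalent at low temperature limits double bromination.

Step 2
Reactants: 2 3,5-bis(benzyloxy)-2-bromophenol
Product: 3 [3,5-bis(benzyloxy)-2-bromophenoxy]trimethylsilane
Conditions: (Me3Si)2NH, THF, 65 °C; evaporation
Reagents that add atoms: hexamethyldisilazane, C[Si](C)(C)N[Si](C)(C)C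
Why: O-silylation of a phenol with a disilazane, with ammonia as the only by-product, so the crude silyl ether can be carried on after evaporation.

Step 3
Reactants: 3 [3,5-bis(benzyloxy)-2-bromophenoxy]trimethylsilane
Product: 6 3,5-bis(benzyloxy)-2-(trimethylsilyl)phenyl trifluoromethanesulfonate, via aryllithium 4 (not isolated), via lithium 2-silylphenolate 5 (not isolated)
Conditions: n-BuLi, THF, −78 °C; then Tf2O, −78 °C to rt
Reagents that add atoms: trifluoromethanesulfonic anhydride, O=S(=O)(OS(=O)(=O)C(F)(F)F)C(F)(F)F
Why: Bromine–lithium exchange gives 4, which undergoes the 1,3 O-to-C silyl shift (retro-Brook rearrangement) to the more stable phenolate 5, and this is triflated in the same flask. The exchange at −78 °C is much faster than deprotonation of the benzylic ether positions.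

Step 4
Reactants: 7 (2,4-dihydroxyphenyl)acetic acid
Product: 8 methyl (2,4-dihydroxyphenyl)acetate
Conditions: MeOH, H2SO4 (cat.), reflux
Reagents that add atoms: methanol, CO
Why: Fischer esterification; the large excess of methanol holds the material as the methyl ester and not as the lactone that the 2-hydroxyl could form.

Step 5
Reactants: 8 methyl (2,4-dihydroxyphenyl)acetate
Product: 9 methyl [2,4-bis(methoxymethoxy)phenyl]acetate
Conditions: MOMCl, i-Pr2NEt, CH2Cl2, 0 °C to rt
Reagents that add atoms: chloromethyl methyl ether, COCCl
Why: O-alkylation of both phenols to methoxymethyl acetals under a mild amine base, which should alkylate the ortho hydroxyl before it can lactonise onto the ester. The acetals tolerate NaH, fluoride, hydrogenolysis, carbonate and heat, and leave under mild acid.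

Step 6
Reactants: 9 methyl [2,4-bis(methoxymethoxy)phenyl]acetate; 10 methyl formate
Product: 12 methyl (2Z)-2-[2,4-bis(methoxymethoxy)phenyl]-3-hydroxyprop-2-enoate, via sodium enolate 11 (not isolated)
Conditions: NaH, THF, 0 °C to rt; AcOH, H2O
Reagents that add atoms: none
Why: Crossed Claisen condensation of the ester enolate with the non-enolisable formate; deprotonation of the acidic product to enolate 11 drives it to completion. Buffered acetic acid work-up frees the enol without touching the acetals.

Step 7
Reactants: 6 3,5-bis(benzyloxy)-2-(trimethylsilyl)phenyl trifluoromethanesulfonate; 12 methyl (2Z)-2-[2,4-bis(methoxymethoxy)phenyl]-3-hydroxyprop-2-enoate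
Product: 16 5,7-bis(benzyloxy)-3-[2,4-bis(methoxymethoxy)phenyl]-4H-chromen-4-one, via 3,5-bis(benzyloxy)benzyne 13 (not isolated), via cesium enolate 14 (not isolated), via aryl cesium adduct 15 (not isolated)
Conditions: CsF (4 equiv), THF, 65 °C; 6 (1.5 equiv) added slowly
Reagents that add atoms: none
Why: Proposed new method: CsF converts enol 12 into cesium enolate 14 and, by attack on silicon with loss of triflate, converts 6 into aryne 13; the enolate oxygen adds to the aryne carbon remote from the flanking benzyloxy group (the future C8a), so the charge of aryl anion 15 sits on the carbon beside that oxygen (the future C4a), where the C–O bond stabilises it inductively. Anion 15 then adds to the ester carbonyl held cis to the aryloxy group (6-exo-trig) and the tetrahedral intermediate loses methoxide, which closes ring C as the pyranone; the hydrogen fluoride from the first deprotonation neutralises the methoxide. The closest known reaction type is the fluoride-induced annulation of arynes with salicylate esters to xanthones, which is the same O-arylation and acyl capture with the enol built into a benzene ring; the known counter-example is the insertion of arynes into beta-keto esters, which starts by C-arylation. No stereocentre is formed. Three selectivities are needed: orientation on the unsymmetrical aryne, which the C5 benzyloxy group beside the triple bond secures; O- over C-attack of the ambident enolate, which should be favoured because the alpha-carbon is fully substituted and screened by the ortho-substituted aryl ring while the terminal formyl oxygen carries most of the charge of the loosely paired cesium enolate; and the Z geometry of the new enol ether, which the chelated, freely equilibrating enolate supplies before the C–O bond fixes it. Slow addition of 6 keeps the aryne concentration low, so that it meets enolate and not product or a second aryne.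

Step 8
Reactants: 16 5,7-bis(benzyloxy)-3-[2,4-bis(methoxymethoxy)phenyl]-4H-chromen-4-one
Product: 17 3-[2,4-bis(methoxymethoxy)phenyl]-5,7-dihydroxy-4H-chromen-4-one
Conditions: H2 (1 atm), Pd/C, EtOAc–THF, rt
Reagents that add atoms: none
Why: Hydrogenolysis of the two benzyl aryl ethers over palladium on carbon in a neutral solvent; the acetals are inert. The reaction is stopped once both benzyl groups are gone, so that the C2–C3 double bond of the chromone is spared.

Step 9
Reactants: 17 3-[2,4-bis(methoxymethoxy)phenyl]-5,7-dihydroxy-4H-chromen-4-one
Product: 18 3-[2,4-bis(methoxymethoxy)phenyl]-5-hydroxy-7-[(3-methylbut-2-en-1-yl)oxy]-4H-chromen-4-one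
Conditions: prenyl bromide (1.1 equiv), K2CO3, acetone, 56 °C
Reagents that add atoms: 1-bromo-3-methylbut-2-ene, CC(C)=CCBr
Why: Williamson ether synthesis; the 7-hydroxyl is the more acidic, being para to the carbonyl-bearing carbon, and is free, whereas the 5-hydroxyl is tied up in a hydrogen bond to the C4 carbonyl and should not alkylate under carbonate. Substitution occurs at the primary allylic carbon.

Step 10
Reactants: 18 3-[2,4-bis(methoxymethoxy)phenyl]-5-hydroxy-7-[(3-methylbut-2-en-1-yl)oxy]-4H-chromen-4-one
Product: 20 3-[2,4-bis(methoxymethoxy)phenyl]-5,7-dihydroxy-8-(2-methylbut-3-en-2-yl)-4H-chromen-4-one, via ortho-dienone 19 (not isolated)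
Conditions: PhNEt2, 190 °C, sealed tube, argon
Reagents that add atoms: none
Why: Aromatic Claisen rearrangement; the [3,3] shift inverts the allyl unit, so the prenyl ether delivers the 1,1-dimethylallyl group and the quaternary carbon, and dienone 19 enolises to the phenol, which removes its transient C8 stereocentre. C8 is expected to be favoured over C6 because in chromones the C7–C8 bond has the higher double-bond character, as in a 2-naphthyl allyl ether. The basic amine solvent keeps acid-promoted follow-up reactions of the product away.

Step 11
Reactants: 20 3-[2,4-bis(methoxymethoxy)phenyl]-5,7-dihydroxy-8-(2-methylbut-3-en-2-yl)-4H-chromen-4-one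
Product: 21 3-(2,4-dihydroxyphenyl)-5,7-dihydroxy-8-(2-methylbut-3-en-2-yl)-4H-chromen-4-one
Conditions: HCl (about 1 M), MeOH, 40 °C
Reagents that add atoms: none
Why: Acid-catalysed acetal exchange removes both methoxymethyl groups as dimethoxymethane. The monosubstituted vinyl group would have to pass through a secondary cation to be captured by O7, which should be slow at this acidity and temperature.

## Compound list

1 | 3,5-bis(benzyloxy)phenol | Oc1cc(OCc2ccccc2)cc(OCc2ccccc2)c1 | starting material
2 | 3,5-bis(benzyloxy)-2-bromophenol | Oc1cc(OCc2ccccc2)cc(OCc2ccccc2)c1Br | intermediate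
3 | [3,5-bis(benzyloxy)-2-bromophenoxy]trimethylsilane | C[Si](C)(C)Oc1cc(OCc2ccccc2)cc(OCc2ccccc2)c1Br | intermediate
4 | [2,4-bis(benzyloxy)-6-(trimethylsilyloxy)phenyl]lithium | [Li]c1c(O[Si](C)(C)C)cc(OCc2ccccc2)cc1OCc1ccccc1 | intermediate
5 | lithium 3,5-bis(benzyloxy)-2-(trimethylsilyl)phenolate | [Li+].[O-]c1cc(OCc2ccccc2)cc(OCc2ccccc2)c1[Si](C)(C)C | intermediate
6 | 3,5-bis(benzyloxy)-2-(trimethylsilyl)phenyl trifluoromethanesulfonate | C[Si](C)(C)c1c(OCc2ccccc2)cc(OCc2ccccc2)cc1OS(=O)(=O)C(F)(F)F | intermediate
7 | (2,4-dihydroxyphenyl)acetic acid | OC(=O)Cc1ccc(O)cc1O | starting material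
8 | methyl (2,4-dihydroxyphenyl)acetate | COC(=O)Cc1ccc(O)cc1O | intermediate
9 | methyl [2,4-bis(methoxymethoxy)phenyl]acetate | COC(=O)Cc1ccc(OCOC)cc1OCOC | intermediate
10 | methyl formate | COC=O | starting material
11 | sodium (1Z)-2-[2,4-bis(methoxymethoxy)phenyl]-3-methoxy-3-oxoprop-1-en-1-olate | COC(=O)/C(=C\[O-])c1ccc(OCOC)cc1OCOC.[Na+] | intermediate
12 | methyl (2Z)-2-[2,4-bis(methoxymethoxy)phenyl]-3-hydroxyprop-2-enoate | COC(=O)/C(=C\O)c1ccc(OCOC)cc1OCOC | intermediate
13 | 3,5-bis(benzyloxy)benzyne (3,5-bis(benzyloxy)-1,2-didehydrobenzene) | C1#CC(OCc2ccccc2)=CC(OCc2ccccc2)=C1 | intermediate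
14 | cesium (1Z)-2-[2,4-bis(methoxymethoxy)phenyl]-3-methoxy-3-oxoprop-1-en-1-olate | COC(=O)/C(=C\[O-])c1ccc(OCOC)cc1OCOC.[Cs+] | intermediate
15 | methyl (2Z)-3-[3,5-bis(benzyloxy)-2-cesiophenoxy]-2-[2,4-bis(methoxymethoxy)phenyl]prop-2-enoate | COC(=O)/C(=C\Oc1cc(OCc2ccccc2)cc(OCc2ccccc2)c1[Cs])c1ccc(OCOC)cc1OCOC | intermediate
16 | 5,7-bis(benzyloxy)-3-[2,4-bis(methoxymethoxy)phenyl]-4H-chromen-4-one | COCOc1ccc(-c2coc3cc(OCc4ccccc4)cc(OCc4ccccc4)c3c2=O)c(OCOC)c1 | intermediate
17 | 3-[2,4-bis(methoxymethoxy)phenyl]-5,7-dihydroxy-4H-chromen-4-one | COCOc1ccc(-c2coc3cc(O)cc(O)c3c2=O)c(OCOC)c1 | intermediate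
18 | 3-[2,4-bis(methoxymethoxy)phenyl]-5-hydroxy-7-[(3-methylbut-2-en-1-yl)oxy]-4H-chromen-4-one | COCOc1ccc(-c2coc3cc(OCC=C(C)C)cc(O)c3c2=O)c(OCOC)c1 | intermediate
19 | 3-[2,4-bis(methoxymethoxy)phenyl]-5-hydroxy-8-(2-methylbut-3-en-2-yl)-4H-chromene-4,7(8H)-dione (racemic at C8, transient) | C=CC(C)(C)C1C(=O)C=C(O)C2=C1OC=C(c1ccc(OCOC)cc1OCOC)C2=O | intermediate
20 | 3-[2,4-bis(methoxymethoxy)phenyl]-5,7-dihydroxy-8-(2-methylbut-3-en-2-yl)-4H-chromen-4-one | C=CC(C)(C)c1c(O)cc(O)c2c(=O)c(-c3ccc(OCOC)cc3OCOC)coc12 | intermediate
21 | 3-(2,4-dihydroxyphenyl)-5,7-dihydroxy-8-(2-methylbut-3-en-2-yl)-4H-chromen-4-one | C=CC(C)(C)c1c(O)cc(O)c2c(=O)c(-c3ccc(O)cc3O)coc12 | target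

## Step count and least certain steps

Total: 11 steps. Longest linear sequence: 8 steps (steps 1–3 or steps 4–6, then steps 7–11).

**Step 7 (key step, proposed new method).**
- What may go wrong: the enolate may attack the aryne through carbon, after which the aryl anion adds to the formyl group and the four-membered alkoxide fragments (formal insertion into the C–CHO bond). The aryl anion may also be protonated before it reaches the ester, or O-arylation may take place from the E enolate, which cannot cyclise. Released methoxide could add to C2 of the product.
- Fallback (known chemistry, from 2 and 9, returning at 16): ester 9 is converted with MeNH(OMe)·HCl and i-PrMgCl in THF into 2-[2,4-bis(methoxymethoxy)phenyl]-N-methoxy-N-methylacetamide F1. Bromophenol 2 is lithiated twice with n-BuLi in THF at −78 °C (O–H, then bromine–lithium exchange) and acylated by F1 to give the deoxybenzoin 1-[2,4-bis(benzyloxy)-6-hydroxyphenyl]-2-[2,4-bis(methoxymethoxy)phenyl]ethan-1-one F2. Heating F2 with Me2NCH(OMe)2 in toluene forms the enaminone, the phenol adds, dimethylamine is lost, and ring C closes by the classical O1–C2 and C2–C3 construction to give 16.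

**Step 10.**
- What may go wrong: poor selectivity between the two ortho positions (migration to C6). On long heating the product phenol may react further, by an abnormal Claisen rearrangement through a spirocyclopropane or by closure of O7 onto the vinyl group.
- Fallback (from 18, returning at 20): acetylation with Ac2O, DMAP and pyridine removes the chelate and gives 3-[2,4-bis(methoxymethoxy)phenyl]-7-[(3-methylbut-2-en-1-yl)oxy]-4-oxo-4H-chromen-5-yl acetate F3. Rearrangement of F3 in PhNEt2 with Ac2O and NaOAc at 190 °C then runs under the bond fixation of the plain chromone and traps the new phenol at once, giving 3-[2,4-bis(methoxymethoxy)phenyl]-8-(2-methylbut-3-en-2-yl)-4-oxo-4H-chromene-5,7-diyl diacetate F4. K2CO3 in MeOH at rt removes both acetates to give 20.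

**Step 1.**
- What may go wrong: bromination at C4 between the benzyloxy groups, or twice, which lowers the supply of the only isomer that can undergo the silyl shift.
- Fallback (from 1, returning at 6): the position is set by directed ortho-metalation instead. Phenol 1 and i-PrNCO with catalytic Et3N give 3,5-bis(benzyloxy)phenyl N-(propan-2-yl)carbamate F5. N-silylation in the flask (TMSOTf, TMEDA), lithiation with n-BuLi at −78 °C at the only kind of position ortho to the carbamate, and TMSCl give 3,5-bis(benzyloxy)-2-(trimethylsilyl)phenyl N-(propan-2-yl)carbamate F6. DBU and Et2NH in MeCN cleave the carbamate to 3,5-bis(benzyloxy)-2-(trimethylsilyl)phenol F7, which is triflated in the same flask with PhNTf2 to give 6.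

**Step 11.**
- What may go wrong: acid-induced addition of the 7-hydroxyl across the vinyl group, or incomplete cleavage of the hindered 2'-acetal, which would call for harsher acid.
- Fallback (from 17, returning at 21): the order is changed so that no acid meets the side chain. HCl in MeOH converts 17 into 3-(2,4-dihydroxyphenyl)-5,7-dihydroxy-4H-chromen-4-one F8. One equivalent of prenyl bromide with K2CO3 in acetone alkylates the most acidic 7-hydroxyl to give 3-(2,4-dihydroxyphenyl)-5-hydroxy-7-[(3-methylbut-2-en-1-yl)oxy]-4H-chromen-4-one F9. Claisen rearrangement of F9 in PhNEt2 at 190 °C then gives 21 directly.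

## Further compounds

F1 | step 7 | 2-[2,4-bis(methoxymethoxy)phenyl]-N-methoxy-N-methylacetamide | CON(C)C(=O)Cc1ccc(OCOC)cc1OCOC
F2 | step 7 | 1-[2,4-bis(benzyloxy)-6-hydroxyphenyl]-2-[2,4-bis(methoxymethoxy)phenyl]ethan-1-one | O=C(Cc1ccc(OCOC)cc1OCOC)c1c(O)cc(OCc2ccccc2)cc1OCc1ccccc1
F3 | step 10 | 3-[2,4-bis(methoxymethoxy)phenyl]-7-[(3-methylbut-2-en-1-yl)oxy]-4-oxo-4H-chromen-5-yl acetate | COCOc1ccc(-c2coc3cc(OCC=C(C)C)cc(OC(C)=O)c3c2=O)c(OCOC)c1
F4 | step 10 | 3-[2,4-bis(methoxymethoxy)phenyl]-8-(2-methylbut-3-en-2-yl)-4-oxo-4H-chromene-5,7-diyl diacetate | C=CC(C)(C)c1c(OC(C)=O)cc(OC(C)=O)c2c(=O)c(-c3ccc(OCOC)cc3OCOC)coc12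
F5 | step 1 | 3,5-bis(benzyloxy)phenyl N-(propan-2-yl)carbamate | CC(C)NC(=O)Oc1cc(OCc2ccccc2)cc(OCc2ccccc2)c1
F6 | step 1 | 3,5-bis(benzyloxy)-2-(trimethylsilyl)phenyl N-(propan-2-yl)carbamate | CC(C)NC(=O)Oc1cc(OCc2ccccc2)cc(OCc2ccccc2)c1[Si](C)(C)C
F7 | step 1 | 3,5-bis(benzyloxy)-2-(trimethylsilyl)phenol | Oc1cc(OCc2ccccc2)cc(OCc2ccccc2)c1[Si](C)(C)C
F8 | step 11 | 3-(2,4-dihydroxyphenyl)-5,7-dihydroxy-4H-chromen-4-one | O=c1c(-c2ccc(O)cc2O)coc2cc(O)cc(O)c12
F9 | step 11 | 3-(2,4-dihydroxyphenyl)-5-hydroxy-7-[(3-methylbut-2-en-1-yl)oxy]-4H-chromen-4-one | CC(C)=CCOc1cc(O)c2c(=O)c(-c3ccc(O)cc3O)coc2c1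
A1 | alternative 1 | 3,5-bis(methoxymethoxy)-2-(2-methylbut-3-en-2-yl)phenol | C=CC(C)(C)c1c(O)cc(OCOC)cc1OCOC
A2 | alternative 1 | 2-acetyl-3,5-bis(methoxymethoxy)phenyl tert-butyl carbonate | CC(=O)c1c(OC(=O)OC(C)(C)C)cc(OCOC)cc1OCOC
A3 | alternative 1 | methylmagnesium bromide | C[Mg]Br
A4 | alternative 1 | vinylmagnesium bromide | C=C[Mg]Br
A5 | alternative 2 | 5-[(4-methoxyphenyl)methoxy]-2-(2-methylbut-3-en-2-yl)-3-{[tri(propan-2-yl)silyl]oxy}phenol | C=CC(C)(C)c1c(O)cc(OCc2ccc(OC)cc2)cc1O[Si](C(C)C)(C(C)C)C(C)C
A6 | alternative 2 | 3-[(4-methoxyphenyl)methoxy]cyclobut-2-en-1-one | COc1ccc(COC2=CC(=O)C2)cc1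
A7 | alternative 2 | [(3,3-dimethylpent-4-en-1-yn-1-yl)oxy]tri(propan-2-yl)silane | C=CC(C)(C)C#CO[Si](C(C)C)(C(C)C)C(C)C
A8 | alternative 3 | 3-[2,4-bis(methoxymethoxy)phenyl]-5-(methoxymethoxy)-7-[(3-methylbut-2-en-1-yl)oxy]-4H-chromen-4-one | COCOc1ccc(-c2coc3cc(OCC=C(C)C)cc(OCOC)c3c2=O)c(OCOC)c1
A9 | alternative 3 | 5-(methoxymethoxy)-2,2-dimethyl-7-[(3-methylbut-2-en-1-yl)oxy]-4H-1,3-benzodioxin-4-one | CC1(C)OC(=O)c2c(OCOC)cc(OCC=C(C)C)cc2O1
A10 | alternative 3 | 4-{(E)-2-[2,4-bis(methoxymethoxy)phenyl]ethenyl}morpholine | COCOc1ccc(/C=C/N2CCOCC2)c(OCOC)c1
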